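**Plan**
Cuts: first the two O–C bonds of the masking groups (3'-O–benzyl, 5-O–methyl). Then the aryl ether bond O1–C8a of ring C, then C3–C4 of the resulting 1,3-diketone, which leaves a ring A aldehyde and a ring B methyl ketone.
Enabling feature: O1 is bound to C8a of the fully substituted ring A, next to C4a, which carries the C4 carbonyl. In 2,3,4,5-tetramethoxybenzaldehyde the future C8a is the only ring carbon still bearing hydrogen, so a bromine leaving group can be placed there with no choice of position.
Forward order: rings A and B come from purchased arenes. Ring A is formylated and brominated, ring B is benzylated and converted to its acetophenone, and aldol addition (C3–C4) followed by oxidation joins them. Ring C, the only ring built, closes by copper-catalysed O-arylation of the diketone enolate.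
BCl3 then frees the 3'-OH and, through chelation to the C4 carbonyl, the 5-OH alone among the ring A ethers.
Stereochemistry: the target has no stereocentre. The two carbinol carbons met on the way are racemic and are erased by oxidation.

Key step: step 8

Remark: 1,2,3,4-tetramethoxybenzene and 3-hydroxy-4,5-dimethoxybenzaldehyde are taken as catalogue chemicals, and the 1,3-diketone is drawn in its diketo form although it should exist largely as the chelated enol.

**Step 1**
Reactants: 1 1,2,3,4-tetramethoxybenzene
Product: 3 2,3,4,5-tetramethoxybenzaldehyde, via 2,3,4,5-tetramethoxyphenyllithium 2 (not isolated)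
Conditions: n-BuLi, TMEDA, THF, 0 °C; DMF, 0 °C to rt; 1 M HCl
Reagents that add atoms: N,N-dimethylformamide, CN(C)C=O
Why: Directed ortho-metalation, in which the terminal methoxy group guides n-BuLi·TMEDA to the adjacent C–H (the two free positions are equivalent by symmetry) and DMF formylates the aryllithium without any Lewis acid that could cleave an ortho methyl ether.

**Step 2**
Reactants: 3 2,3,4,5-tetramethoxybenzaldehyde
Product: 4 2-bromo-3,4,5,6-tetramethoxybenzaldehyde
Conditions: NBS, MeCN, rt, dark
Reagents that add atoms: N-bromosuccinimide, O=C1CCC(=O)N1Br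
Why: Electrophilic aromatic bromination of a ring with a single remaining C–H that lies ortho and para to methoxy groups, on a substrate whose aldehyde offers no enolisable position, so bromine can only enter at the carbon that becomes C8a.

**Step 3**
Reactants: 5 3-hydroxy-4,5-dimethoxybenzaldehyde
Product: 6 3-benzyloxy-4,5-dimethoxybenzaldehyde
Conditions: BnBr, K2CO3, DMF, 50 °C
Reagents that add atoms: benzyl bromide, BrCc1ccccc1
Why: Williamson ether synthesis on the only phenol, giving a benzyl ether that should withstand organometallics, enolates, IBX and hot carbonate and that falls to BCl3 at the end.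

**Step 4**
Reactants: 6 3-benzyloxy-4,5-dimethoxybenzaldehyde
Product: 7 (±)-1-(3-benzyloxy-4,5-dimethoxyphenyl)ethanol
Conditions: MeMgBr, THF, 0 °C; aq. NH4Cl
Reagents that add atoms: methylmagnesium bromide, C[Mg]Br
Why: Grignard 1,2-addition to a non-enolisable aromatic aldehyde, the new carbinol centre forming as a racemate that the next step erases.

**Step 5**
Reactants: 7 (±)-1-(3-benzyloxy-4,5-dimethoxyphenyl)ethanol
Product: 8 1-(3-benzyloxy-4,5-dimethoxyphenyl)ethanone
Conditions: IBX, EtOAc, 80 °C
Reagents that add atoms: none
Why: IBX oxidation of a secondary benzylic alcohol to the aryl methyl ketone under neutral, heterogeneous conditions that leave the aryl ethers untouched.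

**Step 6**
Reactants: 8 1-(3-benzyloxy-4,5-dimethoxyphenyl)ethanone; 4 2-bromo-3,4,5,6-tetramethoxybenzaldehyde
Product: 10 (±)-3-(2-bromo-3,4,5,6-tetramethoxyphenyl)-3-hydroxy-1-(3-benzyloxy-4,5-dimethoxyphenyl)propan-1-one, via lithium enolate 9 (not isolated)
Conditions: LiN(i-Pr)2, THF, −78 °C; then 4, THF, −78 °C; AcOH, −78 °C
Reagents that add atoms: none
Why: Directed crossed aldol addition of a preformed lithium enolate to an aldehyde that cannot enolise, in which low temperature and a cold acidic quench hold back retro-aldol and dehydration, and the single carbinol centre forms as a racemate that the next step removes.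

**Step 7**
Reactants: 10 (±)-3-(2-bromo-3,4,5,6-tetramethoxyphenyl)-3-hydroxy-1-(3-benzyloxy-4,5-dimethoxyphenyl)propan-1-one
Product: 11 1-(2-bromo-3,4,5,6-tetramethoxyphenyl)-3-(3-benzyloxy-4,5-dimethoxyphenyl)propane-1,3-dione
Conditions: IBX (3 equiv), EtOAc, 80 °C
Reagents that add atoms: none
Why: IBX oxidation of a β-hydroxy ketone to the 1,3-diketone, a well-established use of this reagent because it stops at the diketone level without attacking the acidic CH2 between the carbonyls or cleaving the chain.

**Step 8**
Reactants: 11 1-(2-bromo-3,4,5,6-tetramethoxyphenyl)-3-(3-benzyloxy-4,5-dimethoxyphenyl)propane-1,3-dione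
Product: 13 3'-benzyloxy-5,6,7,8,4',5'-hexamethoxyflavone, via caesium enolate 12 (not isolated)
Conditions: CuI (10 mol %), 1,10-phenanthroline (20 mol %), Cs2CO3, dry DMF, 100 °C, Ar
Reagents that add atoms: none
Why: Cs2CO3 converts 11 into the Z-configured enolate 12, which replaces iodide on phenanthroline-bound monovalent copper; the C8a–Br bond, held near the metal by the C4 carbonyl tether, then adds oxidatively to give a seven-membered metallacycle of trivalent copper, and C–O reductive elimination releases 13 and returns the catalyst. The closest known reaction type is the intramolecular Ullmann-type O-arylation of 1-(2-haloaryl)-1,3-diketones to chromones and flavones. Ring C closes as a six-membered ring (O1, C2, C3, C4, C4a, C8a) through the oxygen of the carbonyl on the ring B side, which becomes O1. No stereocentre is formed. The selectivity needed is O- over C-arylation of the ambident enolate, and geometry secures it, because bonding through C3 or through the C4 oxygen would demand a four-membered ring. Four methoxy groups make ring A too electron-rich for an uncatalysed addition–elimination, which is why copper is used, and dry conditions guard the diketone against retro-Claisen cleavage.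

**Step 9**
Reactants: 13 3'-benzyloxy-5,6,7,8,4',5'-hexamethoxyflavone
Product: 15 Gardenin C (5,3'-dihydroxy-6,7,8,4',5'-pentamethoxyflavone), via bis(dichloroboryl) ether 14 (not isolated)
Conditions: BCl3 (3 equiv), C6HMe5 (3 equiv), CH2Cl2, −78 to 0 °C; H2O
Reagents that add atoms: none
Why: Lewis-acid ether cleavage in which BCl3 ionises the benzyl ether at low temperature while pentamethylbenzene traps the benzyl cation (Friedel–Crafts alkylation), and on warming a second BCl3, held in a six-membered chelate between the C4 carbonyl and the C5 oxygen, lets chloride remove only that methyl group before the boron aryloxide 14 is hydrolysed on work-up.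

**Compound list**
1 | 1,2,3,4-tetramethoxybenzene | COc1ccc(OC)c(OC)c1OC | starting material
2 | 2,3,4,5-tetramethoxyphenyllithium (not isolated) | [Li]c1cc(OC)c(OC)c(OC)c1OC | intermediate
3 | 2,3,4,5-tetramethoxybenzaldehyde | COc1cc(C=O)c(OC)c(OC)c1OC | intermediate
4 | 2-bromo-3,4,5,6-tetramethoxybenzaldehyde | COc1c(Br)c(C=O)c(OC)c(OC)c1OC | intermediate
5 | 3-hydroxy-4,5-dimethoxybenzaldehyde | COc1cc(C=O)cc(O)c1OC | starting material
6 | 3-benzyloxy-4,5-dimethoxybenzaldehyde | COc1cc(C=O)cc(OCc2ccccc2)c1OC | intermediate
7 | (±)-1-(3-benzyloxy-4,5-dimethoxyphenyl)ethanol, racemic | COc1cc(C(C)O)cc(OCc2ccccc2)c1OC | intermediate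
8 | 1-(3-benzyloxy-4,5-dimethoxyphenyl)ethanone | COc1cc(C(C)=O)cc(OCc2ccccc2)c1OC | intermediate
9 | lithium enolate of 8 (not isolated) | C=C(O[Li])c1cc(OC)c(OC)c(OCc2ccccc2)c1 | intermediate
10 | (±)-3-(2-bromo-3,4,5,6-tetramethoxyphenyl)-3-hydroxy-1-(3-benzyloxy-4,5-dimethoxyphenyl)propan-1-one, racemic | COc1c(Br)c(C(O)CC(=O)c2cc(OC)c(OC)c(OCc3ccccc3)c2)c(OC)c(OC)c1OC | intermediate
11 | 1-(2-bromo-3,4,5,6-tetramethoxyphenyl)-3-(3-benzyloxy-4,5-dimethoxyphenyl)propane-1,3-dione (diketo form drawn) | COc1c(Br)c(C(=O)CC(=O)c2cc(OC)c(OC)c(OCc3ccccc3)c2)c(OC)c(OC)c1OC | intermediate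
12 | caesium (Z)-enolate of 11 (not isolated) | [Cs+].[O-]/C(=C\C(=O)c1c(Br)c(OC)c(OC)c(OC)c1OC)c1cc(OC)c(OC)c(OCc2ccccc2)c1 | intermediate
13 | 3'-benzyloxy-5,6,7,8,4',5'-hexamethoxyflavone (3'-O-benzyl-5-O-methyl Gardenin C) | COc1cc(-c2cc(=O)c3c(OC)c(OC)c(OC)c(OC)c3o2)cc(OCc2ccccc2)c1OC | intermediate
14 | 5,3'-bis(dichloroboryloxy)-6,7,8,4',5'-pentamethoxyflavone (not isolated) | COc1cc(-c2cc(=O)c3c(OB(Cl)Cl)c(OC)c(OC)c(OC)c3o2)cc(OB(Cl)Cl)c1OC | intermediate
15 | Gardenin C, 5,3'-dihydroxy-6,7,8,4',5'-pentamethoxyflavone | COc1cc(-c2cc(=O)c3c(O)c(OC)c(OC)c(OC)c3o2)cc(O)c1OC | target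

**Step count**
Total step count: 9
Longest linear sequence: 7 steps (from 5 through steps 3, 4, 5, 6, 7, 8 and 9 to 15). Steps 1 and 2 form the two-step ring A branch.

**Steps most likely to fail**

Most at risk is step 8. Oxidative addition may be sluggish at a C–Br bond that is flanked by a methoxy group and a twisted aroyl group on a very electron-rich ring. Retro-Claisen cleavage of the diketone or reductive loss of bromine could then outrun ring closure.
- The fallback changes the leaving group, and with it the substrate. It sets out from 3 and comes back at 13.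
- Aldehyde 3 would be iodinated at its only free carbon (NIS, cat. CF3CO2H, MeCN, rt) to 2-iodo-3,4,5,6-tetramethoxybenzaldehyde F1.
- Addition of enolate 9 at −78 °C should give racemic 3-hydroxy-3-(2-iodo-3,4,5,6-tetramethoxyphenyl)-1-(3-benzyloxy-4,5-dimethoxyphenyl)propan-1-one F2.
- IBX in hot EtOAc should give 1-(2-iodo-3,4,5,6-tetramethoxyphenyl)-3-(3-benzyloxy-4,5-dimethoxyphenyl)propane-1,3-dione F3.
- With Cs2CO3 this forms the caesium (Z)-enolate of the iodo diketone F4. Its weaker C–I bond should meet CuI/1,10-phenanthroline at a markedly lower temperature and close the same O1–C8a bond to 13.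

Second is step 9. Over-demethylation is the danger: once boron is bound at O3' or O5 it can reach the neighbouring 4'- or 6-methoxy group and cleave it. If the mixture is kept too cold, cleavage at C5 stays incomplete.
- The fallback separates the two unmaskings into mechanistically unrelated operations. It sets out from 13 and comes back at 15.
- MgI2·OEt2 in toluene–Et2O at 70 °C binds only in the pocket between the C4 carbonyl and the C5 oxygen. After acidic work-up it should give 3'-benzyloxy-5-hydroxy-6,7,8,4',5'-pentamethoxyflavone F5.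
- The 3'-oxygen stays benzylated in this operation, so no metal aryloxide sits beside the 4'-methoxy group.
- Hydrogenolysis (H2, 1 atm, Pd/C, EtOAc–MeOH, rt) then removes the benzyl group under neutral conditions that spare the C2–C3 double bond and every methyl ether, giving 15.

Third is step 6. Addition to a di-ortho-substituted aldehyde is reversible, so retro-aldol on warming or loss of water to the enone may erode the adduct. The crowded carbinol it creates may also oxidise slowly in step 7.
- The fallback reverses the polarity of the two partners. It sets out from 4, uses 6, and comes back at 11.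
- MeMgBr (THF, 0 °C) would convert 4 into racemic 1-(2-bromo-3,4,5,6-tetramethoxyphenyl)ethanol F6.
- IBX would oxidise this to 1-(2-bromo-3,4,5,6-tetramethoxyphenyl)ethanone F7, a ketone too hindered to condense with itself.
- LiN(i-Pr)2 at −78 °C gives the lithium enolate of the ring A methyl ketone F8, which adds to the unhindered aldehyde 6. The product is racemic 1-(2-bromo-3,4,5,6-tetramethoxyphenyl)-3-hydroxy-3-(3-benzyloxy-4,5-dimethoxyphenyl)propan-1-one F9.
- The carbinol of F9 now lies next to the open ring B, and IBX should oxidise it to the same diketone 11.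

**Further compounds**
F1 | step 8 | 2-iodo-3,4,5,6-tetramethoxybenzaldehyde | COc1c(I)c(C=O)c(OC)c(OC)c1OC
F2 | step 8 | 3-hydroxy-3-(2-iodo-3,4,5,6-tetramethoxyphenyl)-1-(3-benzyloxy-4,5-dimethoxyphenyl)propan-1-one, racemic | COc1c(I)c(C(O)CC(=O)c2cc(OC)c(OC)c(OCc3ccccc3)c2)c(OC)c(OC)c1OC
F3 | step 8 | 1-(2-iodo-3,4,5,6-tetramethoxyphenyl)-3-(3-benzyloxy-4,5-dimethoxyphenyl)propane-1,3-dione | COc1c(I)c(C(=O)CC(=O)c2cc(OC)c(OC)c(OCc3ccccc3)c2)c(OC)c(OC)c1OC
F4 | step 8 | caesium (Z)-enolate of the iodo diketone | [Cs+].[O-]/C(=C\C(=O)c1c(I)c(OC)c(OC)c(OC)c1OC)c1cc(OC)c(OC)c(OCc2ccccc2)c1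
F5 | step 9 | 3'-benzyloxy-5-hydroxy-6,7,8,4',5'-pentamethoxyflavone | COc1cc(-c2cc(=O)c3c(O)c(OC)c(OC)c(OC)c3o2)cc(OCc2ccccc2)c1OC
F6 | step 6 | 1-(2-bromo-3,4,5,6-tetramethoxyphenyl)ethanol, racemic | COc1c(Br)c(C(C)O)c(OC)c(OC)c1OC
F7 | step 6 | 1-(2-bromo-3,4,5,6-tetramethoxyphenyl)ethanone | COc1c(Br)c(C(C)=O)c(OC)c(OC)c1OC
F8 | step 6 | lithium enolate of the ring A methyl ketone | C=C(O[Li])c1c(Br)c(OC)c(OC)c(OC)c1OC
F9 | step 6 | 1-(2-bromo-3,4,5,6-tetramethoxyphenyl)-3-hydroxy-3-(3-benzyloxy-4,5-dimethoxyphenyl)propan-1-one, racemic | COc1c(Br)c(C(=O)CC(O)c2cc(OC)c(OC)c(OCc3ccccc3)c2)c(OC)c(OC)c1OC
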